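The numbers in the tables are calculated for substances that don't exist, noise included.

I decided to read the runs against charge times time, not against the clock.

| flask | starting complex | incoming ligand | remark | time |
|---|---|---|---|---|
| cedar | 0.050 M | 2.5 equiv | run made earlier |  |
| elm | 0.070 M | 2.5 equiv | run made earlier |  |
| ash | 0.11 M | 2.5 equiv | run made earlier |  |
| Thursday's | 0.050 M | 2.50 equiv (fed, over 1.5 h) | all else is in the flask from the start; the feed brings no volume worth counting | 2.0 h |
| Sunday's | 0.050 M | 2.50 equiv | everything together at the start | 2.0 h |
| Friday's | 0.050 M (fed, over 1.5 h) | 2.50 equiv | all else is in the flask from the start; the feed brings no volume worth counting | 2.0 h |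

cedar run (percent of the starting complex charged)

| time / min | complex with two exchanged / % | complex with one exchanged / % |
|---|---|---|
| 20.0 | 12.7 | 49.3 |
| 40.0 | 27.2 | 52.4 |
| 60.0 | 36.8 | 49.8 |
| 80.0 | 44.0 | 46.4 |
| 90.0 | 47.9 | 44.6 |
| 120 | 53.8 | 39.9 |

elm run (percent of the starting complex charged)

| time / h | complex with two exchanged / % | complex with one exchanged / % |
|---|---|---|
| 0.417 | 23.5 | 52.1 |
| 0.833 | 40.8 | 49.0 |
| 1.33 | 53.0 | 41.7 |
| 1.50 | 56.5 | 39.3 |
| 2.00 | 63.0 | 34.3 |
| 2.50 | 66.5 | 31.0 |

ash run (percent of the starting complex charged)

| time / h | complex with two exchanged / % | complex with one exchanged / % |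
|---|---|---|
| 0.200 | 17.7 | 51.4 |
| 0.333 | 29.3 | 52.2 |
| 0.500 | 39.8 | 49.4 |
| 0.833 | 52.8 | 41.6 |
| 1.33 | 63.8 | 33.5 |
| 2.50 | 74.1 | 24.8 |

(standard deviation of a reading: 0.5 percentage points)

* the flask that comes out highest in amount of complex with two exchanged, in percent of the starting complex charged; "all alike" if 1.5 percentage points covers them all (Thursday's / Sunday's / Friday's / all alike)
* amount of complex with two exchanged at the end, in percent of the starting complex charged, Thursday's
* amount of complex with two exchanged at the end, in percent of the starting complex charged, Sunday's
* amount of complex with two exchanged at the end, in percent of the starting complex charged, Friday's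

Did the clock matter, or the dose? I scaled each clock time by the run's charge over cedar's, and called the result cedar time. Elm at 1.33 h stood at 112 min of cedar time, and ash at 0.833 h at 110 min. They read 53.0% and 52.8% of complex with two exchanged, apart by 0.2 percentage points, less than the scatter of 0.5 points. Elm had spent 29.8 min more on the clock, yet it read no lower. So I let the slowing follow cedar time too.

What does a feed cost? A steady feed (semi-batch) holds each portion back by 0.750 h on average. Thursday's mean cedar time, 75.0 min, is therefore shorter than Sunday's 2.0 h.

What does that give? Between cedar's readings it gave 42.2% for Thursday's, against 53.8% for Sunday's, a repeat of cedar. Friday's has the same mean, so I gave it the same figure. That put Sunday's highest in my reckoning.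

The forecast also chose Sunday's, with 26%, 54% and 30% for Thursday's, Sunday's and Friday's. It read the slowing as “activity dying from the start of the run, whatever has been added”. My figure for Thursday's and Friday's stood above its own for each.

The flasks gave 43.8%, 54.5% and 31.6% in that order, so Sunday's led.

    starting complex + incoming ligand → leaving ligand + complex with one exchanged (k = 0.0122 M⁻¹ s⁻¹)
    complex with one exchanged + incoming ligand → leaving ligand + complex with two exchanged (k = 0.00361 M⁻¹ s⁻¹)
    starting complex ⇌ dormant form (K = 0.460, k = 0.00617 s⁻¹)
    2 incoming ligand → homo dimer (k = 6.40 × 10⁻⁴ M⁻¹ s⁻¹)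

Thursday's stood at 75.0 min of cedar time, and my 42.2% lay 1.6 points under that flask, but 11 points over Friday's. The neighbour was Sunday's left until 5.0 h, which is also its cedar time, since its charge is cedar's. Elm's last reading stands at 3.50 h of cedar time, with 66.5%, and ash's at 5.50 h, with 74.1%. A straight line between them gave 72.2%. The neighbour held 72.6% of complex with two exchanged.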